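**Retrosynthetic overview**

1. Numbering (elemane): ring A is the cyclohexane C5–C6–C7–C8–C9–C10 and ring B the γ-lactone O–C6–C7–C11–C12; C10 carries methyl and vinyl (C1=C2), C5 the acrylic acid C4(=C3)–C15, C8 the angelate.
2. Late stage: allyl ester cleavage, unmasking of the ring B exo-methylene from a Mannich base, and angeloylation of the free C8 alcohol.
3. Key disconnection: ring A is cut at C5–C6 and C8–C9 into a C6–C7–C8 dielectrophile (a lactone acetal aldehyde with ring B in place) and a C5–C10–C9 dinucleophile.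
4. Enabling feature: C6 and C8 are carbinol carbons 1,3 to each other on ring A, C5 bears a 2-carboxyallyl group (the SE2′ product of a 2-(silylmethyl)acrylate), and C9H2–C10–vinyl is the ring-opened form of a cyclopropylcarbinyl boronate. Both bonds therefore arise by carbonyl-type additions that also create the acrylate and the vinyl group.
5. Ring order: ring B first (menthyloxyfuranone, sets C7), a temporary cyclopropane second (asymmetric Simmons–Smith reaction, sets C10), ring A last in the key step, where the cyclopropane is opened.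

Key step: step 11

Remark on the chemistry: the C11 stereocentre made in step 9 is drawn trans to C8; it is of no consequence, because step 13 destroys it.

**Step 1**
Reactants: 1 prop-2-yn-1-ol; 2 methylmagnesium bromide; 3 iodine
Product: 5 (2Z)-3-iodo-2-methylprop-2-en-1-ol, via alkenylmagnesium alkoxide 4 (not isolated)
Conditions: MeMgBr (2.2 equiv), CuI (10 mol%), Et2O, −10 to 20 °C; then I2 (1.1 equiv), THF, −78 to 0 °C; H2O
Reagents that add atoms: methylmagnesium bromide (C[Mg]Br); iodine (II)
Why: Copper-catalysed anti-carbomagnesiation of the propargylic alkoxide puts methyl on the inner carbon and magnesium cis to the CH2O group in a five-membered chelate, so iodinolysis with retention should give the (Z)-iodide only (carbometalation of a propargylic alcohol).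

**Step 2**
Reactants: 5 (2Z)-3-iodo-2-methylprop-2-en-1-ol; 6 2,2′-methylenebis(4,4,5,5-tetramethyl-1,3,2-dioxaborolane)
Product: 7 (2Z)-2-methyl-4-(4,4,5,5-tetramethyl-1,3,2-dioxaborolan-2-yl)but-2-en-1-ol
Conditions: 6 (1.5 equiv), Pd(P(t-Bu)3)2 (5 mol%), KOH (aq., 3 equiv), 1,4-dioxane, 20 °C
Reagents that add atoms: 2,2′-methylenebis(4,4,5,5-tetramethyl-1,3,2-dioxaborolane) (CC1(C)OB(CB2OC(C)(C)C(C)(C)O2)OC1(C)C)
Why: Suzuki–Miyaura coupling of a geminal bis(boronate), in which hydroxide activates one boron only, should give the allylic boronate with retention of the (Z)-geometry and tolerate the free alcohol.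

**Step 3**
Reactants: 7 (2Z)-2-methyl-4-(4,4,5,5-tetramethyl-1,3,2-dioxaborolan-2-yl)but-2-en-1-ol; 8 diiodomethane
Product: 9 [(1S,2R)-1-methyl-2-[(4,4,5,5-tetramethyl-1,3,2-dioxaborolan-2-yl)methyl]cyclopropyl]methanol
Conditions: Et2Zn (2.2 equiv), CH2I2 (4.4 equiv), DME, (4R,5R)-2-butyl-N,N,N′,N′-tetramethyl-1,3,2-dioxaborolane-4,5-dicarboxamide (1.2 equiv), CH2Cl2, −10 to 20 °C
Reagents that add atoms: diiodomethane (ICI)
Why: Hydroxyl-directed asymmetric Simmons–Smith cyclopropanation under control of the chiral dioxaborolane should add CH2 to one face of the (Z)-alkene, so the ligand sets the quaternary carbon (the later C10) and the neighbouring CH, the (Z)-geometry fixes CH2OH and CH2B cis, and the allylic boronate becomes an unreactive cyclopropylcarbinyl boronate.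

**Step 4**
Reactants: 9 [(1S,2R)-1-methyl-2-[(4,4,5,5-tetramethyl-1,3,2-dioxaborolan-2-yl)methyl]cyclopropyl]methanol
Product: 10 (1S,2R)-1-methyl-2-[(4,4,5,5-tetramethyl-1,3,2-dioxaborolan-2-yl)methyl]cyclopropane-1-carbaldehyde
Conditions: Dess–Martin periodinane (1.3 equiv), NaHCO3, CH2Cl2, 0 to 20 °C
Reagents that add atoms: none
Why: Dess–Martin oxidation of a primary alcohol should be clean, since the α-carbon is quaternary and cannot epimerise and the pinacol boronate is inert to the oxidant.

**Step 5**
Reactants: 11 prop-2-en-1-yl 2-(diethoxyphosphoryl)acetate; 12 (iodomethyl)trimethylsilane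
Product: 13 prop-2-en-1-yl 2-(diethoxyphosphoryl)-3-(trimethylsilyl)propanoate (racemic)
Conditions: NaH (1.05 equiv), DME, 0 to 60 °C
Reagents that add atoms: (iodomethyl)trimethylsilane (C[Si](C)(C)CI)
Why: C-alkylation of the sodium phosphonoacetate with a primary iodide (phosphonate alkylation) should stop after one alkylation because the product carbanion is more hindered.

**Step 6**
Reactants: 10 (1S,2R)-1-methyl-2-[(4,4,5,5-tetramethyl-1,3,2-dioxaborolan-2-yl)methyl]cyclopropane-1-carbaldehyde; 13 prop-2-en-1-yl 2-(diethoxyphosphoryl)-3-(trimethylsilyl)propanoate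
Product: 14 prop-2-en-1-yl (2Z)-3-{(1S,2R)-1-methyl-2-[(4,4,5,5-tetramethyl-1,3,2-dioxaborolan-2-yl)methyl]cyclopropyl}-2-[(trimethylsilyl)methyl]prop-2-enoate
Conditions: 13 (1.2 equiv), NaH (1.2 equiv), THF, 0 to 20 °C
Reagents that add atoms: none
Why: Horner–Wadsworth–Emmons olefination of the non-enolisable aldehyde with the α-branched phosphonate should give mainly the alkene with the ester trans to the cyclopropyl group ((Z) by the sequence rule); no stereocentre is formed.

**Step 7**
Reactants: 15 5-hydroxyfuran-2(5H)-one; 16 (1S,2R,5S)-(+)-menthol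
Product: 17 (5S)-5-{[(1S,2R,5S)-5-methyl-2-(propan-2-yl)cyclohexyl]oxy}furan-2(5H)-one
Conditions: camphor-10-sulfonic acid (cat.), toluene, reflux (−H2O); crystallisation from hexane
Reagents that add atoms: (1S,2R,5S)-menthol (C[C@H]1CC[C@@H]([C@H](C1)O)C(C)C)
Why: Acid-catalysed acetalisation of the lactol with (+)-menthol gives two C5 epimers that equilibrate under acid, and the (5S)-epimer should crystallise, as the mirror image of the (5R)-epimer does in the (−)-menthol series.

**Step 8**
Reactants: 17 (5S)-5-(menthyloxy)furan-2(5H)-one; 18 methanol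
Product: 19 (4R,5S)-4-(hydroxymethyl)-5-{[(1S,2R,5S)-5-methyl-2-(propan-2-yl)cyclohexyl]oxy}oxolan-2-one
Conditions: hν (350 nm), Ph2CO (0.2 equiv), MeOH, 20 °C
Reagents that add atoms: methanol (CO)
Why: Benzophenone-sensitised conjugate radical addition (photochemical hydroxymethylation) should bring the nucleophilic hydroxymethyl radical to the β-carbon anti to the menthyloxy group, which sets C4 of the lactone (C7 of the target).

**Step 9**
Reactants: 19 (4R,5S)-4-(hydroxymethyl)-5-(menthyloxy)oxolan-2-one; 20 N,N-dimethylmethaniminium iodide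
Product: 21 (3R,4R,5S)-3-[(dimethylamino)methyl]-4-(hydroxymethyl)-5-{[(1S,2R,5S)-5-methyl-2-(propan-2-yl)cyclohexyl]oxy}oxolan-2-one
Conditions: LiN(i-Pr)2 (2.2 equiv), THF, −78 °C; then 20 (1.5 equiv), −78 to 0 °C; H2O
Reagents that add atoms: N,N-dimethylmethaniminium iodide (C[N+](C)=C.[I-])
Why: Mannich alkylation of the lactone enolate (alkoxide enolate dianion) with the iminium salt should occur anti to the C4 substituent and installs the latent exo-methylene as an amine that survives the Lewis acids of step 11.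

**Step 10**
Reactants: 21 (3R,4R,5S)-3-[(dimethylamino)methyl]-4-(hydroxymethyl)-5-(menthyloxy)oxolan-2-one
Product: 22 (2S,3R,4R)-4-[(dimethylamino)methyl]-2-{[(1S,2R,5S)-5-methyl-2-(propan-2-yl)cyclohexyl]oxy}-5-oxooxolane-3-carbaldehyde
Conditions: Dess–Martin periodinane (1.3 equiv), CH2Cl2, 0 to 20 °C; used at once
Reagents that add atoms: none
Why: Dess–Martin oxidation of the primary alcohol should be safe because the formyl-bearing centre already sits in the all-trans arrangement, so that epimerisation cannot erode it.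

**Step 11**
Reactants: 14 prop-2-en-1-yl (2Z)-3-{(1S,2R)-1-methyl-2-[(pinacolatoboryl)methyl]cyclopropyl}-2-[(trimethylsilyl)methyl]prop-2-enoate; 22 (2S,3R,4R)-4-[(dimethylamino)methyl]-2-(menthyloxy)-5-oxooxolane-3-carbaldehyde
Product: 24 prop-2-en-1-yl (5R,6R,7R,8S,10S,11R)-13-(dimethylamino)-8-hydroxy-11,13-dihydroelema-1,3-dien-12,6-olid-15-oate, via cyclopropyl lactone aldehyde 23 (not isolated)
Conditions: 14 (1.2 equiv), Me3SiOTf (2.2 equiv), CH2Cl2, −78 to −30 °C; then PhBCl2 (2.0 equiv), −78 to 20 °C; aq. NaHCO3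
Reagents that add atoms: none
Why: Proposed new method: a one-flask (3+3) annulation in which Me3SiOTf first ionises the menthyl acetal of 22 to a five-membered acyloxocarbenium ion at C6 that the 2-(allyloxycarbonyl)allylsilane of 14 attacks through C5 (anti-SE2′, open transition state) to give 23 with the C4 acrylate unit, and PhBCl2 then turns the cyclopropylcarbinyl boronate into a chloroborane that binds the C8 aldehyde and delivers C9 to it through a six-membered cyclic transition state while the C1–C9 cyclopropane bond opens to the C10 vinyl group. The closest known reaction types are the Hosomi–Sakurai allylation of lactol-derived acyloxocarbenium ions with 2-(silylmethyl)acrylates and the PhBCl2-promoted homoallylboration of aldehydes with cyclopropylcarbinyl pinacol boronates; new are their pairing in one flask and the ring-closing use of the second. Ring A is closed by this homoallylboration as a 6-exo-trig carbonyl addition through a chair-like bicyclic transition state, and ring B is carried over from 22. C6 is set by the C7 formyl group (attack trans to it on the planar lactone cation, hence the trans ring fusion), C5 by attack on the alkene face turned away from the cis CH2B arm of the cyclopropane, C8 by the chair transition state that places the oxygen and C7 equatorial, and C10 is carried unchanged from the cyclopropane. The step needs the pairing C5 to C6 before C9 to C8, which should be secured because the pinacol boronate is inert to cations until PhBCl2 is added and the ester-deactivated allylsilane reacts with the acyloxocarbenium ion but not with the aldehyde.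

**Step 12**
Reactants: 24 prop-2-en-1-yl (5R,6R,7R,8S,10S,11R)-13-(dimethylamino)-8-hydroxy-11,13-dihydroelema-1,3-dien-12,6-olid-15-oate; 25 angelic acid, (2Z)-2-methylbut-2-enoic acid
Product: 26 prop-2-en-1-yl (5R,6R,7R,8S,10S,11R)-8-(angeloyloxy)-13-(dimethylamino)-11,13-dihydroelema-1,3-dien-12,6-olid-15-oate
Conditions: 25 (3 equiv), 2,4,6-trichlorobenzoyl chloride (3 equiv), Et3N (6 equiv), toluene, 20 °C; then 24, 75 °C
Reagents that add atoms: angelic acid (C/C=C(/C)C(=O)O)
Why: Yamaguchi-type esterification through the mixed 2,4,6-trichlorobenzoic anhydride, run without a pyridine catalyst so that the (Z)-ester should not isomerise to the tiglate, acylates the only hydroxyl group and creates no stereocentre.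

**Step 13**
Reactants: 26 prop-2-en-1-yl (5R,6R,7R,8S,10S,11R)-8-(angeloyloxy)-13-(dimethylamino)-11,13-dihydroelema-1,3-dien-12,6-olid-15-oate
Product: 28 prop-2-en-1-yl (5R,6R,7R,8S,10S)-8-(angeloyloxy)elema-1,3,11(13)-trien-12,6-olid-15-oate, via trimethylammonium iodide 27 (not isolated)
Conditions: MeI (10 equiv), MeCN, 20 °C; then NaHCO3 (aq.), EtOAc, 20 °C
Reagents that add atoms: none
Why: Quaternisation of the tertiary amine followed by E1cB loss of trimethylamine from the β-ammonium lactone (Hofmann-type elimination) should unveil the α-methylene lactone under conditions that leave the angelate and the allyl ester intact.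

**Step 14**
Reactants: 28 prop-2-en-1-yl (5R,6R,7R,8S,10S)-8-(angeloyloxy)elema-1,3,11(13)-trien-12,6-olid-15-oate
Product: 29 (5R,6R,7R,8S,10S)-8-(angeloyloxy)elema-1,3,11(13)-trien-12,6-olid-15-oic acid (target, CNP0256928.3)
Conditions: Pd(PPh3)4 (5 mol%), PhSiH3 (2 equiv), CH2Cl2, 20 °C
Reagents that add atoms: none
Why: Tsuji–Trost deallylation, in which zerovalent palladium ionises the allyl ester to a π-allyl complex that PhSiH3 reduces, is neutral and should spare the angelate, the lactone and both exo-methylene groups.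

**Compound list**

1 | prop-2-yn-1-ol | C#CCO | starting material
2 | methylmagnesium bromide | C[Mg]Br | starting material
3 | iodine | II | starting material
4 | (Z)-alkenylmagnesium alkoxide from carbomagnesiation of 1 (Mg cis to CH2O) | Br[Mg]/C=C(/C)CO[Mg]Br | intermediate
5 | (2Z)-3-iodo-2-methylprop-2-en-1-ol | OC/C(C)=C\I | intermediate
6 | 2,2′-methylenebis(4,4,5,5-tetramethyl-1,3,2-dioxaborolane) | CC1(C)OB(CB2OC(C)(C)C(C)(C)O2)OC1(C)C | starting material
7 | (2Z)-2-methyl-4-(4,4,5,5-tetramethyl-1,3,2-dioxaborolan-2-yl)but-2-en-1-ol | OC/C(C)=C\CB1OC(C)(C)C(C)(C)O1 | intermediate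
8 | diiodomethane | ICI | starting material
9 | [(1S,2R)-1-methyl-2-[(4,4,5,5-tetramethyl-1,3,2-dioxaborolan-2-yl)methyl]cyclopropyl]methanol (CH2OH and CH2B cis) | OC[C@@]1(C)C[C@H]1CB1OC(C)(C)C(C)(C)O1 | intermediate
10 | (1S,2R)-1-methyl-2-[(4,4,5,5-tetramethyl-1,3,2-dioxaborolan-2-yl)methyl]cyclopropane-1-carbaldehyde | O=C[C@@]1(C)C[C@H]1CB1OC(C)(C)C(C)(C)O1 | intermediate
11 | prop-2-en-1-yl 2-(diethoxyphosphoryl)acetate | C=CCOC(=O)CP(=O)(OCC)OCC | starting material
12 | (iodomethyl)trimethylsilane | C[Si](C)(C)CI | starting material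
13 | prop-2-en-1-yl 2-(diethoxyphosphoryl)-3-(trimethylsilyl)propanoate (racemic) | C=CCOC(=O)C(C[Si](C)(C)C)P(=O)(OCC)OCC | intermediate
14 | prop-2-en-1-yl (2Z)-3-{(1S,2R)-1-methyl-2-[(4,4,5,5-tetramethyl-1,3,2-dioxaborolan-2-yl)methyl]cyclopropyl}-2-[(trimethylsilyl)methyl]prop-2-enoate | C=CCOC(=O)/C(C[Si](C)(C)C)=C/[C@@]1(C)C[C@H]1CB1OC(C)(C)C(C)(C)O1 | intermediate
15 | 5-hydroxyfuran-2(5H)-one (racemic lactol) | O=C1C=CC(O)O1 | starting material
16 | (1S,2R,5S)-(+)-menthol | C[C@H]1CC[C@@H]([C@H](C1)O)C(C)C | starting material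
17 | (5S)-5-{[(1S,2R,5S)-5-methyl-2-(propan-2-yl)cyclohexyl]oxy}furan-2(5H)-one | O=C1C=C[C@@H](O[C@H]2C[C@@H](C)CC[C@@H]2C(C)C)O1 | intermediate
18 | methanol | CO | starting material
19 | (4R,5S)-4-(hydroxymethyl)-5-{[(1S,2R,5S)-5-methyl-2-(propan-2-yl)cyclohexyl]oxy}oxolan-2-one | OC[C@H]1CC(=O)O[C@@H]1O[C@H]1C[C@@H](C)CC[C@@H]1C(C)C | intermediate
20 | N,N-dimethylmethaniminium iodide | C[N+](C)=C.[I-] | starting material
21 | (3R,4R,5S)-3-[(dimethylamino)methyl]-4-(hydroxymethyl)-5-{[(1S,2R,5S)-5-methyl-2-(propan-2-yl)cyclohexyl]oxy}oxolan-2-one (all-trans) | OC[C@H]1[C@H](CN(C)C)C(=O)O[C@@H]1O[C@H]1C[C@@H](C)CC[C@@H]1C(C)C | intermediate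
22 | (2S,3R,4R)-4-[(dimethylamino)methyl]-2-{[(1S,2R,5S)-5-methyl-2-(propan-2-yl)cyclohexyl]oxy}-5-oxooxolane-3-carbaldehyde | O=C[C@H]1[C@H](CN(C)C)C(=O)O[C@@H]1O[C@H]1C[C@@H](C)CC[C@@H]1C(C)C | intermediate
23 | lactone aldehyde in which the menthyloxy group of 22 is replaced, trans to the formyl group, by C5 bearing the allyl acrylate unit and the intact (1S,2R)-cyclopropyl boronate (C5, C6, C7 as in the target) | O=C[C@H]1[C@H](CN(C)C)C(=O)O[C@@H]1[C@@H](C(=C)C(=O)OCC=C)[C@@]1(C)C[C@H]1CB1OC(C)(C)C(C)(C)O1 | intermediate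
24 | prop-2-en-1-yl (5R,6R,7R,8S,10S,11R)-13-(dimethylamino)-8-hydroxy-11,13-dihydroelema-1,3-dien-12,6-olid-15-oate | C=C[C@]1(C)C[C@H](O)[C@H]2[C@H](CN(C)C)C(=O)O[C@@H]2[C@H]1C(=C)C(=O)OCC=C | intermediate
25 | angelic acid, (2Z)-2-methylbut-2-enoic acid | C/C=C(/C)C(=O)O | starting material
26 | prop-2-en-1-yl (5R,6R,7R,8S,10S,11R)-8-(angeloyloxy)-13-(dimethylamino)-11,13-dihydroelema-1,3-dien-12,6-olid-15-oate | C=C[C@]1(C)C[C@H](OC(=O)/C(C)=C\C)[C@H]2[C@H](CN(C)C)C(=O)O[C@@H]2[C@H]1C(=C)C(=O)OCC=C | intermediate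
27 | N-methyl ammonium iodide of 26 | C=C[C@]1(C)C[C@H](OC(=O)/C(C)=C\C)[C@H]2[C@H](C[N+](C)(C)C)C(=O)O[C@@H]2[C@H]1C(=C)C(=O)OCC=C.[I-] | intermediate
28 | prop-2-en-1-yl (5R,6R,7R,8S,10S)-8-(angeloyloxy)elema-1,3,11(13)-trien-12,6-olid-15-oate | C=C[C@]1(C)C[C@H](OC(=O)/C(C)=C\C)[C@H]2C(=C)C(=O)O[C@@H]2[C@H]1C(=C)C(=O)OCC=C | intermediate
29 | (5R,6R,7R,8S,10S)-8-(angeloyloxy)elema-1,3,11(13)-trien-12,6-olid-15-oic acid | C=C[C@]1(C)C[C@H](OC(=O)/C(C)=C\C)[C@H]2C(=C)C(=O)O[C@@H]2[C@H]1C(=C)C(=O)O | target

**Step count and risks**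

Total step count: 14. Longest linear sequence: 9 steps (1, 2, 3, 4, 6, 11, 12, 13, 14).

Steps most likely to fail:

1. Step 11 (Proposed new method). What may go wrong: the intermolecular allylsilane addition may show poor facial selectivity at C5; the acyloxocarbenium ion may lose the C7 proton instead of being trapped; the two nucleophilic sites may pair with the wrong electrophiles; or the boron-mediated ring closure may not take place. The fallback sets out from 14 and 22 and comes back to the route at 26. It inverts the order of the two bond formations and uses only reactions with direct precedent. PhBCl2 (CH2Cl2, −78 °C) would first join 14 and 22 by intermolecular homoallylboration of the aldehyde to the ring-A-seco homoallylic alcohol F1. Acylation as in step 12 would give its angelate F2. CF3CO2H in wet THF would hydrolyse the menthyl acetal to the lactol F3, and Me3SiCHN2 in MeOH would trap the open form as the aldehyde methyl ester F4. TiCl4 (CH2Cl2, −78 °C) would then close ring A by an intramolecular Hosomi–Sakurai reaction on the open-chain aldehyde (chair transition state, substituents equatorial) to the hydroxy ester F5, which TsOH in warm toluene would lactonise to 26.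

2. Step 3. What may go wrong: loss of the allylic boron by protodeboronation or allyl transfer under the zinc carbenoid conditions, and low facial selectivity of the methylene delivery. The fallback sets out from 5 and comes back at 9; it cyclopropanates before the boron is introduced. The same dioxaborolane-mediated Simmons–Smith reaction on the vinyl iodide 5 would give cis-(2-iodo-1-methylcyclopropyl)methanol F6, and t-BuMe2SiCl with imidazole its silyl ether F7. Iodine–lithium exchange (t-BuLi, Et2O, −78 °C; cyclopropyllithiums keep their configuration) and quench with i-PrOB(pin) would give the cyclopropyl boronate F8. Matteson homologation (BrCH2Cl, n-BuLi, THF, −78 to 20 °C) would insert CH2 with retention to the cyclopropylcarbinyl boronate F9, and HCl in MeOH would remove the silyl group to give 9.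

3. Step 12. What may go wrong: isomerisation of the angelate to the tiglate during acylation, and slow acylation of the hindered secondary alcohol. The fallback sets out from 24 and comes back at 26; it builds the (Z)-double bond on the substrate instead of carrying it in. Esterification of 24 (DCC, DMAP cat., CH2Cl2) with 2-[bis(2,2,2-trifluoroethoxy)phosphoryl]propanoic acid would give the phosphonate ester F10, and a (Z)-selective Still–Gennari olefination (KN(SiMe3)2, 18-crown-6, THF, −78 °C, then acetaldehyde) would give 26.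

**Further compounds**

F1 | step 11 | prop-2-en-1-yl (2Z,4S,6S)-4-ethenyl-6-hydroxy-4-methyl-6-[(2S,3R,4R)-4-[(dimethylamino)methyl]-2-(menthyloxy)-5-oxooxolan-3-yl]-2-[(trimethylsilyl)methyl]hex-2-enoate | C=C[C@@](C)(/C=C(\C[Si](C)(C)C)C(=O)OCC=C)C[C@H](O)[C@H]1[C@H](CN(C)C)C(=O)O[C@@H]1O[C@H]1C[C@@H](C)CC[C@@H]1C(C)C
F2 | step 11 | angelate of F1 | C=C[C@@](C)(/C=C(\C[Si](C)(C)C)C(=O)OCC=C)C[C@H](OC(=O)/C(C)=C\C)[C@H]1[C@H](CN(C)C)C(=O)O[C@@H]1O[C@H]1C[C@@H](C)CC[C@@H]1C(C)C
F3 | step 11 | lactol from F2 (menthyloxy replaced by OH, both anomers) | C=C[C@@](C)(/C=C(\C[Si](C)(C)C)C(=O)OCC=C)C[C@H](OC(=O)/C(C)=C\C)[C@H]1[C@H](CN(C)C)C(=O)OC1O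
F4 | step 11 | open-chain aldehyde methyl ester from F3 | C=C[C@@](C)(/C=C(\C[Si](C)(C)C)C(=O)OCC=C)C[C@H](OC(=O)/C(C)=C\C)[C@H](C=O)[C@H](CN(C)C)C(=O)OC
F5 | step 11 | ring A hydroxy ester (6-hydroxy, methyl ester at C12, not yet lactonised) | C=C[C@]1(C)C[C@H](OC(=O)/C(C)=C\C)[C@@H]([C@H](CN(C)C)C(=O)OC)[C@H](O)[C@H]1C(=C)C(=O)OCC=C
F6 | step 3 | [(1R,2R)-2-iodo-1-methylcyclopropyl]methanol (I and CH2OH cis) | OC[C@@]1(C)C[C@H]1I
F7 | step 3 | tert-butyldimethylsilyl ether of F6 | CC(C)(C)[Si](C)(C)OC[C@@]1(C)C[C@H]1I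
F8 | step 3 | cis-cyclopropyl pinacol boronate silyl ether | CC(C)(C)[Si](C)(C)OC[C@@]1(C)C[C@H]1B1OC(C)(C)C(C)(C)O1
F9 | step 3 | tert-butyldimethylsilyl ether of 9 | CC(C)(C)[Si](C)(C)OC[C@@]1(C)C[C@H]1CB1OC(C)(C)C(C)(C)O1
F10 | step 12 | 8-O-{2-[bis(2,2,2-trifluoroethoxy)phosphoryl]propanoyl} ester of 24 | C=C[C@]1(C)C[C@H](OC(=O)C(C)P(=O)(OCC(F)(F)F)OCC(F)(F)F)[C@H]2[C@H](CN(C)C)C(=O)O[C@@H]2[C@H]1C(=C)C(=O)OCC=C
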